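Each molecule of substrate stays on the books as substrate, intermediate, target or isomer of the product, so the intermediate we are asked for is the charge less the substrate still standing and less what has gone on with the coupling partner.

    coupling partner + intermediate ⇌ target (K1 = 7500 M⁻¹, k1 = 9.5 M⁻¹ s⁻¹)
    substrate → intermediate (k2 = 0.072 s⁻¹)
    target ⇌ isomer of the product (K3 = 0.30, k3 = 0.098 s⁻¹)

| flask | substrate | coupling partner | time | remark |
|---|---|---|---|---|
| north-east | 1.0 mM | 1.10 equiv (fed, over 0.800 min) | 1.0 min | all but coupling partner at the start; coupling partner goes in evenly over 0.800 min, the run ends at 1.0 min |
| south-east | 1.0 mM | 1.10 equiv | 1.0 min | everything together in a closed stirred flask, run for 1.0 min |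
| north | 1.0 mM | 1.10 equiv |  | one stirred flow tank at steady state, fed with the mixture as stated, mean residence time 1.0 min |
| north-west | 1.0 mM | 1.10 equiv | 1.0 min | plug flow through a tube for 1.0 min, no back-mixing |

* the set-up with the highest amount of intermediate at the outlet or at the end, in percent of the substrate put in ("none" if the first two lie within 2 percentage points) (north-east / south-east / north / north-west / none)
* amount of intermediate at the outlet or at the end, in percent of the substrate put in, north-east
* amount of intermediate at the outlet or at the end, in percent of the substrate put in, south-east
* amount of intermediate at the outlet or at the end, in percent of the substrate put in, north
* amount of intermediate at the outlet or at the end, in percent of the substrate put in, north-west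

- the stated concentrations are those of everything mixed, before any reaction; amounts are the same in each set-up
- the feed brings no volume worth counting
- run time (north-east): 1.0 min

We follow one molecule of intermediate. With [coupling partner] held fixed, its coupling is a pseudo-first-order loss, and at the full charge the rate is 0.0105 s⁻¹. Multiplied by the run time this gives the exposure, 0.627, the mean number of couplings met by a molecule present from start to end with the partner unspent.

In the closed flask (south-east), we first hold the partner at its full charge and let the intermediate be born at rate constant 0.072 s⁻¹, which gives a floor:

floor = 60.9%

The balance then allows at most the charge less that floor to have been taken, so [coupling partner] stays above 0.709 mM. Running the same reckoning at that lower strength gives a ceiling: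

rate = 0.00674 s⁻¹, ceiling = 72.2%

The ceiling sets aside the way back, whose constant 0.00127 s⁻¹ is smaller than the full coupling rate. The tube (north-west) has the same clock, so it takes the same bracket.

In the fed flask (north-east), a ramp over 0.800 min amounts to losing half the dosing time, so the exposure falls to 0.376. A molecule born at the first instant therefore gives a floor:

fed floor = 67.7%

That is higher than the closed floor but lies inside the closed bracket, so our hand reckoning stops short of an ordering.

The forecast names north-east, with 74% there, 66.8% closed, 66.8% in the tube and 55.8% in the stirred tank (north), holding that “feeding the partner gradually holds its concentration low”. Its closed figure lies inside our bracket.

The simulation gives north-east as best, with 74.0% there, 66.7% in the closed flask, 66.7% in the tube and 55.8% in the stirred tank. With the coupling struck out, that tank gives 81.2%. At its outlet, target 19.8% and isomer of the product 5.64% have taken their share of partner, which scales the exposure down to 0.482. A molecule of intermediate in a stirred tank leaves before coupling with chance one over one plus exposure, so with the way back set aside our estimate for the tank is 54.8% of intermediate, against 55.8% found at its outlet.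

The constants used here are those of an exercise; the rest is arithmetic.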